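All runs come from a simulation with constants of no real substance, noise included.

If free enzyme is lost at a rate that goes with the square of its amount, while substrate is used pseudo-first-order at each moment's enzyme, the one rate integrates in closed form. The depth, ln(1/rest), with rest the fraction of the charge not yet target, follows c·ln(1 + t/τ), where τ shrinks as the enzyme charge grows and c does not depend on that charge. Well beyond τ, each equal factor of time therefore adds the same depth, and time enters as the product of enzyme charge and time, the enzyme clock.

all flasks: substrate 20 mM; free enzyme 0.10 µM
- Monday's: temperature 20 °C; the very flask that is asked about, followed so far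
- Tuesday's: temperature 15 °C; run made earlier
- flask: temperature 20 °C; time 8.0 min

| Monday's: time / min | Monday's: target / % | Tuesday's: time / min | Tuesday's: target / % |
|---|---|---|---|
| 0.667 | 32.4 | 0.667 | 30.1 |
| 1.50 | 47.1 | 1.50 | 45.3 |
| 3.00 | 59.5 | 3.00 | 58.2 |
| 5.00 | 67.7 | 5.00 | 66.4 |

(scatter of a reading: 0.5 percentage points)

- delta: at 8.0 min add free enzyme, 100 % of the amount charged, then wait 4.0 min
- zeta: at 8.0 min take out 90 % of the target then present, then wait 4.0 min
- theta: change nothing and wait 4.0 min more
- eta: at 8.0 min raise the temperature by 15 K, then wait 4.0 min

- target, in percent of the substrate first charged, at 8.0 min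
- the option that brings most further target ("none" if no option brings more than 2 percentage points) (delta / zeta / theta / eta / none)
- target present, with what was taken out counted in, in percent of the substrate first charged, after delta
- target present, with what was taken out counted in, in percent of the substrate first charged, after zeta

- removed target is counted in
- additions bring no volume worth counting

Monday's flask gains depth at 0.294 min⁻¹ between its first two readings and 0.113 min⁻¹ between its last two, so the rate per unit of substrate falls, though these readings cannot part enzyme loss from hindrance by target. Between those last two readings the depth gained per e-fold of time is 0.443, the log-time slope, and Tuesday's flask gives 0.427.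

Time comes first: carried on from Monday's last reading, with depth 1.13, the slope puts target in the asked flask near 73.8 %, and theta near 78.1 %. Enzyme is next: a flask charged from the start with twice the enzyme would read 83.9 % at the end of the wait, and this reckoning takes that as the low mark for delta, whose added enzyme arrives fresh. Its gain of 10 percentage points is larger than theta's 4.3 points. Temperature is poorly read: Tuesday's flask lies 0.0395 in depth below Monday's, a thin gap against the scatter, so this reckoning puts no number of its own on eta and expects a gain of the order of theta's. Taking out target leaves the clock as it is, so zeta stands at theta's value, with any hindrance by target on top.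

The forecast gives 73.7 %, chooses delta, and puts delta at 90.8 % and zeta at 78.2 %, holding that “removing target should change nothing”.

The flask gives 73.1 % against the slope's 73.8 %, and delta gains most, 13 points, reaching 86.2 %; zeta reaches 81.9 %, and theta 77.4 % against the slope's 78.1 %.

    free enzyme → unfolded enzyme (k = 2.30 × 10⁻⁵ s⁻¹, Ea = 202 kJ mol⁻¹)
    substrate + free enzyme → target + free enzyme, rate k2*[substrate]*[free enzyme]/(1 + ([substrate]/Km2) + ([target]/Kp2)) (0.0620 M, 6.80 mM, k = 2.10 × 10⁵ M⁻¹ s⁻¹, Ea = 16.0 kJ mol⁻¹)
    2 free enzyme → spent catalyst (k = 60000 M⁻¹ s⁻¹, Ea = 19.0 kJ mol⁻¹)
    substrate → uncatalysed product (k = 9.40 × 10⁻⁵ s⁻¹, Ea = 103 kJ mol⁻¹)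
    (constants at 20 °C)

The neighbouring flask holds 4.0 × 10⁻⁴ mM of free enzyme, 4.00 times the charge, so at 8.0 min its enzyme clock reads as Monday's flask at 32.0 min. The slope carried that far gives 85.8 %, and the neighbouring flask stands at 85.8 % target with 13 % of its substrate left.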